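## The problem

Compound 20 consists of two six-membered carbocycles that share no atom. Ring A is a hexasubstituted benzene (2,4,6-trihydroxy, 3-methyl, 5-(3-phenylpropanoyl)) and ring B is the enol of a 3,3,5,5-tetramethylcyclohexane-2,4,6-trione; they are joined only through one sp3 methine, C1 of a 3-methylbutyl chain. This methine is the only stereocentre (S). Nothing else in the molecule can relay or correct it, so an external chiral catalyst has to set it, and no later step may ionise it. The methine sits between two vinylogous acids, each a good carbon leaving group, so heat with weak base or acid opens a retro-Michael path to racemisation, and acid also condenses a ring A hydroxyl with a ring B carbonyl to a pyran. A free phloroglucinol ring A is easily oxidised and would be C-alkylated by any electrophile meant for ring B, and the ring B enol is about as acidic as a carboxylic acid, so it is deprotonated first in every basic step. The enabling feature is the substitution of ring B: C2, C4 and C6 carry oxygen, C3 and C5 carry two methyl groups each, and C1 carries the side chain. This is the pattern a 2-alkylphloroglucinol gives when each of its two unsubstituted ring carbons is methylated twice. Ring B can therefore stay aromatic until the stereocentre has been made by an enantioselective Friedel–Crafts reaction, and ring A, with its 1,3,5-oxygen pattern, is then folded polyketide-style from the two-carbon chain that reaction leaves behind.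

## Retrosynthesis

**20 to 18.** The first cut is the ring A bond between the acyl-bearing carbon and the hydroxylated carbon next to the methyl-bearing carbon. Read as a Claisen condensation, it opens ring A to triketo ester 19, the methanolysis product of 4-hydroxy-2-pyrone 18. Removing the 3-phenylpropanoyl group instead would demand a late Lewis-acid acylation beside the acid-labile methine. The mirror-image Claisen at the other flank would attack an ester next to the bulky side-chain carbon. Pyrone 18 is an isomer of 20 with one carbocycle fewer. The forward step must open a fully substituted pyrone and close the ring through the only doubly activated methylene without touching the stereocentre.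

**18 to 15 and 17.** The bond between the pyrone 6-methylene and the ketone carbonyl is cut, giving 6-methylpyrone 15 and N-methoxy-N-methylamide 17 (from acid chloride 16). Adding the phenylpropanoyl unit last keeps an enolisable ketone out of the earlier enolate steps. A four-carbon 3-oxoacyl donor would shorten the route but carries an acidic methylene that would quench the polyanion. The forward step needs selective deprotonation of the 6-methyl group of 15.

**15 to 14, then 12 and 13.** The lactone C–O bond is opened to diketo ester 14, and the bond between C4 of 14 and its acetyl group is cut to β-keto ester 12 and acetamide 13. This is where the future side-chain-bearing carbon of ring A gains its second carbonyl neighbour. It reacts as the γ-carbon of a β-keto ester polyanion, its most basic site, with a small electrophile. Acylating the same carbon earlier, as the α-carbon of ester 8, would save two steps but would put the hindered carbon next to the ester that must be attacked in the last step.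

**12 to 10 and 11, then 9 and 8.** The bond between the ketone carbon and the methyl-bearing α-carbon is cut to enol lactone 10 and methyl propanoate 11. The enol lactone activates the carboxyl group and ties up the ring B enol at once, and on opening it releases ring B as an inert enolate. A direct Claisen on methyl ester 8 would be shorter but meets a β-branched, enolisable ester beside an anionic ring. Lactone 10 comes from acid 9 by dehydration and 9 from ester 8 by saponification.

**8 to 5 and 6 (key step).** Four C–CH3 bonds of ring B are cut, two at each quaternary carbon. The precursor is the 2-alkylphloroglucinol 7, formed in the flask from dihydrocoumarin 5 and methoxide, and the electrophile is iodomethane 6. Building the two quaternary carbons by C–C(=O) bond formation (Dieckmann-type) would require acylation of tertiary carbanions, whereas here an aromatic ring supplies the carbons and oxygens ready-made. The forward step must alkylate at carbon, not oxygen, and stop at four methyl groups.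

**5 to 4, 3, then 1 and 2.** The phenols are masked as benzyl ethers (4), the lactone is taken back to lactol 3, and the aryl–C4 bond is cut to 3,5-bis(benzyloxy)phenol 1 and (E)-5-methylhex-2-enal 2. The benzyl ethers leave only one kind of nucleophilic site, ortho to the free hydroxyl, and tolerate the lactol oxidation. Free phloroglucinol would be alkylated more than once and would not survive an oxidant. The forward step is an iminium-catalysed Friedel–Crafts alkylation, which sets the stereocentre.

## Roads not taken

**Alternative 1:** The cut runs through three bonds of ring A. The cyclobutenone A2, which already carries the stereocentre at C4, is heated with siloxyalkyne A3; electrocyclic opening to a vinylketene, [2+2] addition of the alkyne, a second opening and a 6π closure (Danheiser benzannulation) give phenol A1. Its merits are real: ring A forms in one neutral thermal step with fixed regiochemistry and three differentiated oxygens. That is clearly faster than the six operations (steps 7 to 12) the chosen plan spends on ring A. Its weak points lie around that step. A1 lacks both the acyl group and ring B. Ring B would have to be built from the ester chain through two quaternary carbons, and the acyl group would have to be added by Friedel–Crafts chemistry beside an acid-labile methine. A2 also needs its own enantioselective synthesis, and A3 is a sensitive reagent. The chosen plan sets against the shorter ring A a one-step ring B from an inexpensive aromatic, and an acyl ketone that arrives in the same step that closes ring A.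

**Alternative 2:** Two bonds of ring B are cut: from the former lactone carbonyl to a gem-dimethyl carbon, and from the lactone α-carbon to an ester carbonyl. Forward, the lithium enolate of keto ester A5 is C-acylated by dihydrocoumarin A6, which carries the complete, benzyl-protected ring A and has the (4R) configuration. LiN(SiMe3)2 then closes ring B by a Dieckmann reaction to give A4, and hydrogenolysis would finish the synthesis. This is the shortest route on paper and better than the chosen plan in step economy, since ring A is never built and the Dieckmann closure has no competing acidic site. Its risks lie in two places. One is C-acylation of a fully substituted ketone enolate by an aryl lactone that can instead enolise or lose phenoxide to a ketene. The other is the preparation of A6, which needs an enantioselective Friedel–Crafts reaction at the single flanked position of a ketone-deactivated, pentasubstituted phenol, a substrate class without close precedent. The chosen plan is longer but sets its stereocentre on a simple dialkoxyphenol of a well-precedented type and forms no quaternary carbon by acylation.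

**Alternative 3:** Ring B is cut at the two bonds to the carbonyl carbon that lies between the gem-dimethyl carbons. Forward, excess LiN(i-Pr)2 converts diketone A8 into a polyanion, and dimethyl carbonate A9 acylates both isopropyl carbons in turn to give A7. The attraction is that ring B comes from two isobutyryl units and a one-carbon reagent while ring A is present from the start. The weak points are many. Two tertiary carbanions must be generated beside an already enolised diketone and acylated at carbon, not oxygen. A8 has no obvious enantioselective origin. A7 still lacks the 3-phenylpropanoyl group, which would have to be added with 16 under Friedel–Crafts conditions beside the acid-labile methine. The chosen plan makes the same two quaternary carbons by methylating an aromatic ring, an easier bond to form, and it installs the acyl group without acid. Alternative 3 is better only in never having to construct ring A.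

Key step: step 4

Assumption: phenol 1 and enal 2 are taken as purchased. Centres formed as epimer mixtures (C2 of 3, C2 of 12, C2 and C4 of 14 and 19) later become sp2 carbons and are left undefined.

Step 1
Reactants: 1 3,5-bis(benzyloxy)phenol; 2 (E)-5-methylhex-2-enal
Product: 3 (4S)-5,7-bis(benzyloxy)-4-(2-methylpropyl)-3,4-dihydro-2H-chromen-2-ol (mixture of C2 epimers)
Conditions: (R)-2-[diphenyl(trimethylsilyloxy)methyl]pyrrolidine (20 mol %), PhCO2H (20 mol %), toluene, 0 °C to rt
Reagents that add atoms: none
Why: Iminium-catalysed Friedel–Crafts alkylation with hemiacetal formation, a cascade known for 3,5-dialkoxyphenols and naphthols with enals. The diphenyl(silyloxy)methyl group of the (R)-catalyst shields one face of the (E)-iminium ion, so the arene carbon ortho to the hydroxyl adds to the open face of C3 of 2 and should give the (S) centre, which ring closure to the lactol then fixes.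

Step 2
Reactants: 3 (4S)-5,7-bis(benzyloxy)-4-(2-methylpropyl)-3,4-dihydro-2H-chromen-2-ol
Product: 4 (4S)-5,7-bis(benzyloxy)-4-(2-methylpropyl)-3,4-dihydro-2H-chromen-2-one
Conditions: Dess–Martin periodinane (1.3 equiv), CH2Cl2, rt
Reagents that add atoms: none
Why: Oxidation of a lactol to a lactone with a hypervalent iodine reagent under near-neutral conditions; the benzyl ethers and the C4 centre, which has no acidic hydrogen, should be unaffected.

Step 3
Reactants: 4 (4S)-5,7-bis(benzyloxy)-4-(2-methylpropyl)-3,4-dihydro-2H-chromen-2-one
Product: 5 (4S)-5,7-dihydroxy-4-(2-methylpropyl)-3,4-dihydro-2H-chromen-2-one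
Conditions: H2 (1 atm), Pd/C (10 wt %), EtOAc, rt
Reagents that add atoms: none
Why: Hydrogenolysis of aryl benzyl ethers; the aryl lactone and the benzylic C–C bond at C4 are not cleaved under these conditions, and an aprotic solvent avoids premature opening of the lactone.

Step 4
Reactants: 5 (4S)-5,7-dihydroxy-4-(2-methylpropyl)-3,4-dihydro-2H-chromen-2-one; 6 iodomethane
Product: 8 methyl (3S)-3-(2-hydroxy-3,3,5,5-tetramethyl-4,6-dioxocyclohex-1-en-1-yl)-5-methylhexanoate, via ring-opened triphenol methyl ester 7 (not isolated)
Conditions: NaOMe (6 equiv), MeOH, 0 °C; MeI (4.2 equiv, in portions), rt to 45 °C; 1 M HCl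
Reagents that add atoms: iodomethane, CI; sodium methoxide, [Na+].[O-]C
Why: Methoxide transesterifies the aryl lactone of 5 and gives the phenoxide of 7. Each phenoxide of this 2-alkylphloroglucinol is the enolate of a cyclohexanetrione tautomer and is alkylated by 6 at an unsubstituted ring carbon in an SN2 reaction. That carbon is still enolisable after the first methyl group and takes a second, which makes it quaternary and fixes the neighbouring carbonyl groups; the same happens at the other free carbon, so four C–CH3 bonds form and the ring is dearomatised to the enolate of 8. The closest known reaction type is the exhaustive C-methylation of acyl- and alkylphloroglucinols with iodomethane and methoxide to 4,4,6,6-tetramethylcyclohexane-1,3,5-triones. No ring is closed and no stereocentre is created; the existing centre carries no acidic hydrogen and ring B is present only as its anion, so it cannot leave and the centre should survive. The step needs C- over O-alkylation, which methanol favours by hydrogen bonding to the phenoxide oxygens. It also needs alkylation to stop at four: the fifth site, the ring carbon carrying the branched secondary chain, is shielded, and the final enolate is a delocalised vinylogous carboxylate, so a limited charge of 6 should suffice. Any enol methyl ether formed is a vinylogous ester and should be hydrolysed back to 8 by the aqueous acid work-up.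

Step 5
Reactants: 8 methyl (3S)-3-(2-hydroxy-3,3,5,5-tetramethyl-4,6-dioxocyclohex-1-en-1-yl)-5-methylhexanoate
Product: 9 (3S)-3-(2-hydroxy-3,3,5,5-tetramethyl-4,6-dioxocyclohex-1-en-1-yl)-5-methylhexanoic acid
Conditions: LiOH (3 equiv), THF/H2O, rt; then 1 M HCl
Reagents that add atoms: lithium hydroxide, [Li+].[OH-]
Why: Ester saponification; ring B is present as its enolate and has no enolisable carbon between the carbonyl groups, so it should resist hydroxide, and the stereocentre is not acidic.

Step 6
Reactants: 9 (3S)-3-(2-hydroxy-3,3,5,5-tetramethyl-4,6-dioxocyclohex-1-en-1-yl)-5-methylhexanoic acid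
Product: 10 (4S)-6,6,8,8-tetramethyl-4-(2-methylpropyl)-3,4-dihydro-2H-chromene-2,5,7(6H,8H)-trione
Conditions: Ac2O, NaOAc (0.2 equiv), 80 °C
Reagents that add atoms: none
Why: Enol lactonisation of a 5-oxo acid through the mixed anhydride; the ring B enol oxygen closes the six-membered lactone, as in the known 3,4-dihydro-2H-chromene-2,5-diones derived from cyclic 1,3-diones.

Step 7
Reactants: 10 (4S)-6,6,8,8-tetramethyl-4-(2-methylpropyl)-3,4-dihydro-2H-chromene-2,5,7(6H,8H)-trione; 11 methyl propanoate
Product: 12 methyl (5S)-5-(2-hydroxy-3,3,5,5-tetramethyl-4,6-dioxocyclohex-1-en-1-yl)-2,7-dimethyl-3-oxooctanoate (mixture of C2 epimers)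
Conditions: LiN(i-Pr)2 (2.6 equiv), 11 (2.5 equiv), THF, −78 °C; then 10, −78 to −40 °C; 1 M HCl
Reagents that add atoms: none
Why: Claisen-type C-acylation of an ester enolate by an enol lactone (the first stage of a Fujimoto–Belleau reaction). The lactone carbonyl is the only unhindered, activated carbonyl, the leaving group is the inert ring B enolate, and a second equivalent of enolate deprotonates the β-keto ester and prevents further addition.

Step 8
Reactants: 12 methyl (5S)-5-(2-hydroxy-3,3,5,5-tetramethyl-4,6-dioxocyclohex-1-en-1-yl)-2,7-dimethyl-3-oxooctanoate; 13 N-methoxy-N-methylacetamide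
Product: 14 methyl (5S)-4-acetyl-5-(2-hydroxy-3,3,5,5-tetramethyl-4,6-dioxocyclohex-1-en-1-yl)-2,7-dimethyl-3-oxooctanoate (mixture of C2 and C4 epimers and enol forms)
Conditions: LiN(i-Pr)2 (3.3 equiv), THF, −78 to 0 °C; 13 (1.3 equiv), −78 to 0 °C; cold 1 M HCl
Reagents that add atoms: none
Why: γ-Acylation of a β-keto ester polyanion. After the ring B enol and C2–H are deprotonated, C4 is the last-formed and most nucleophilic carbanion, and the chelated adduct of the N-methoxy-N-methylamide holds until work-up, so neither proton transfer nor double addition should interfere.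

Step 9
Reactants: 14 methyl (5S)-4-acetyl-5-(2-hydroxy-3,3,5,5-tetramethyl-4,6-dioxocyclohex-1-en-1-yl)-2,7-dimethyl-3-oxooctanoate
Product: 15 4-hydroxy-5-[(1S)-1-(2-hydroxy-3,3,5,5-tetramethyl-4,6-dioxocyclohex-1-en-1-yl)-3-methylbutyl]-3,6-dimethyl-2H-pyran-2-one
Conditions: DBU (3 equiv), toluene, 80 °C; cold 1 M HCl
Reagents that add atoms: none
Why: Base-mediated lactonisation of a 3,5-diketo ester to a 4-hydroxy-2-pyrone, in which the enolate oxygen of the acetyl group attacks the methyl ester. The basic medium keeps ring B anionic, so it can neither leave nor condense, and both epimeric centres become sp2.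

Step 10
Reactants: 16 3-phenylpropanoyl chloride
Product: 17 N-methoxy-N-methyl-3-phenylpropanamide
Conditions: MeNHOMe·HCl (1.1 equiv), K2CO3 (2.5 equiv), EtOAc/H2O, 0 °C to rt
Reagents that add atoms: N,O-dimethylhydroxylamine hydrochloride, CNOC.Cl
Why: Schotten–Baumann amide formation from an acid chloride.

Step 11
Reactants: 15 4-hydroxy-5-[(1S)-1-(2-hydroxy-3,3,5,5-tetramethyl-4,6-dioxocyclohex-1-en-1-yl)-3-methylbutyl]-3,6-dimethyl-2H-pyran-2-one; 17 N-methoxy-N-methyl-3-phenylpropanamide
Product: 18 4-hydroxy-5-[(1S)-1-(2-hydroxy-3,3,5,5-tetramethyl-4,6-dioxocyclohex-1-en-1-yl)-3-methylbutyl]-3-methyl-6-(2-oxo-4-phenylbutyl)-2H-pyran-2-one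
Conditions: LiN(i-Pr)2 (3.3 equiv), THF, −78 to −20 °C; 17 (1.3 equiv), −78 to 0 °C; cold 1 M HCl
Reagents that add atoms: none
Why: Side-chain acylation of a 4-hydroxy-6-methyl-2-pyrone polyanion. After the two acidic hydroxyls, only the 6-methyl group gives a carbanion conjugated with the lactone carbonyl (the 3-methyl group and the methine do not), and the amide adduct is stable until work-up.

Step 12
Reactants: 18 4-hydroxy-5-[(1S)-1-(2-hydroxy-3,3,5,5-tetramethyl-4,6-dioxocyclohex-1-en-1-yl)-3-methylbutyl]-3-methyl-6-(2-oxo-4-phenylbutyl)-2H-pyran-2-one
Product: 20 1-{2,4,6-trihydroxy-3-[(1S)-1-(2-hydroxy-3,3,5,5-tetramethyl-4,6-dioxocyclohex-1-en-1-yl)-3-methylbutyl]-5-methylphenyl}-3-phenylpropan-1-one, via open-chain triketo ester 19 (not isolated)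
Conditions: Mg(OMe)2 (6 equiv), MeOH, reflux; cold 1 M HCl
Reagents that add atoms: none
Why: Polyketide-type fold of a 6-(2-oxoalkyl)-4-hydroxy-2-pyrone to an acylphloroglucinol: methoxide opens the lactone to the magnesium chelate of 19, the doubly activated C6 methylene attacks the methyl ester (Claisen condensation, 6-exo-trig), and enolisation gives ring A. The competing aldol closure from C2 cannot aromatise because C2 carries the methyl group, and both rings flanking the methine are fully deprotonated, so neither can depart and the stereocentre should be retained.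

**Compound list**

1 | 3,5-bis(benzyloxy)phenol | Oc1cc(OCc2ccccc2)cc(OCc2ccccc2)c1 | starting material
2 | (E)-5-methylhex-2-enal | CC(C)C/C=C/C=O | starting material
3 | (4S)-5,7-bis(benzyloxy)-4-(2-methylpropyl)-3,4-dihydro-2H-chromen-2-ol (C2 epimers) | OC1C[C@H](CC(C)C)c2c(OCc3ccccc3)cc(OCc3ccccc3)cc2O1 | intermediate
4 | (4S)-5,7-bis(benzyloxy)-4-(2-methylpropyl)-3,4-dihydro-2H-chromen-2-one | O=C1C[C@H](CC(C)C)c2c(OCc3ccccc3)cc(OCc3ccccc3)cc2O1 | intermediate
5 | (4S)-5,7-dihydroxy-4-(2-methylpropyl)-3,4-dihydro-2H-chromen-2-one | O=C1C[C@H](CC(C)C)c2c(O)cc(O)cc2O1 | intermediate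
6 | iodomethane | CI | starting material
7 | methyl (3S)-5-methyl-3-(2,4,6-trihydroxyphenyl)hexanoate | COC(=O)C[C@H](CC(C)C)c1c(O)cc(O)cc1O | intermediate (not isolated)
8 | methyl (3S)-3-(2-hydroxy-3,3,5,5-tetramethyl-4,6-dioxocyclohex-1-en-1-yl)-5-methylhexanoate | COC(=O)C[C@H](CC(C)C)C1=C(O)C(C)(C)C(=O)C(C)(C)C1=O | intermediate
9 | (3S)-3-(2-hydroxy-3,3,5,5-tetramethyl-4,6-dioxocyclohex-1-en-1-yl)-5-methylhexanoic acid | OC(=O)C[C@H](CC(C)C)C1=C(O)C(C)(C)C(=O)C(C)(C)C1=O | intermediate
10 | (4S)-6,6,8,8-tetramethyl-4-(2-methylpropyl)-3,4-dihydro-2H-chromene-2,5,7(6H,8H)-trione | O=C1C[C@H](CC(C)C)C2=C(O1)C(C)(C)C(=O)C(C)(C)C2=O | intermediate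
11 | methyl propanoate | CCC(=O)OC | starting material
12 | methyl (5S)-5-(2-hydroxy-3,3,5,5-tetramethyl-4,6-dioxocyclohex-1-en-1-yl)-2,7-dimethyl-3-oxooctanoate (C2 epimers) | COC(=O)C(C)C(=O)C[C@H](CC(C)C)C1=C(O)C(C)(C)C(=O)C(C)(C)C1=O | intermediate
13 | N-methoxy-N-methylacetamide | CC(=O)N(C)OC | starting material
14 | methyl (5S)-4-acetyl-5-(2-hydroxy-3,3,5,5-tetramethyl-4,6-dioxocyclohex-1-en-1-yl)-2,7-dimethyl-3-oxooctanoate (C2 and C4 epimers) | COC(=O)C(C)C(=O)C(C(C)=O)[C@H](CC(C)C)C1=C(O)C(C)(C)C(=O)C(C)(C)C1=O | intermediate
15 | 4-hydroxy-5-[(1S)-1-(2-hydroxy-3,3,5,5-tetramethyl-4,6-dioxocyclohex-1-en-1-yl)-3-methylbutyl]-3,6-dimethyl-2H-pyran-2-one | CC1=C([C@H](CC(C)C)C2=C(O)C(C)(C)C(=O)C(C)(C)C2=O)C(O)=C(C)C(=O)O1 | intermediate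
16 | 3-phenylpropanoyl chloride | O=C(Cl)CCc1ccccc1 | starting material
17 | N-methoxy-N-methyl-3-phenylpropanamide | CON(C)C(=O)CCc1ccccc1 | intermediate
18 | 4-hydroxy-5-[(1S)-1-(2-hydroxy-3,3,5,5-tetramethyl-4,6-dioxocyclohex-1-en-1-yl)-3-methylbutyl]-3-methyl-6-(2-oxo-4-phenylbutyl)-2H-pyran-2-one | O=C(CCc1ccccc1)CC1=C([C@H](CC(C)C)C2=C(O)C(C)(C)C(=O)C(C)(C)C2=O)C(O)=C(C)C(=O)O1 | intermediate
19 | methyl 4-[(1S)-1-(2-hydroxy-3,3,5,5-tetramethyl-4,6-dioxocyclohex-1-en-1-yl)-3-methylbutyl]-2-methyl-3,5,7-trioxo-9-phenylnonanoate (C2 and C4 epimers) | COC(=O)C(C)C(=O)C([C@H](CC(C)C)C1=C(O)C(C)(C)C(=O)C(C)(C)C1=O)C(=O)CC(=O)CCc1ccccc1 | intermediate (not isolated)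
20 | 1-{2,4,6-trihydroxy-3-[(1S)-1-(2-hydroxy-3,3,5,5-tetramethyl-4,6-dioxocyclohex-1-en-1-yl)-3-methylbutyl]-5-methylphenyl}-3-phenylpropan-1-one | Cc1c(O)c(C(=O)CCc2ccccc2)c(O)c([C@H](CC(C)C)C2=C(O)C(C)(C)C(=O)C(C)(C)C2=O)c1O | target

**Step count and least certain steps**

Total: 12 steps. Longest linear sequence: 11 steps (steps 1 to 9, 11 and 12); step 10 is a one-step side branch.

**Step 4 (key step).** The most likely failure is alkylation that does not stop where intended. Every intermediate is an ambident enolate of similar reactivity, so methylation may run on to the substituted ring carbon or to oxygen, or leave partly methylated material. The fallback sets out from enal 2 and replaces the methylation of a chiral substrate by conjugate addition of the preformed tetramethyl trione. 2,2,4,4-Tetramethylcyclohexane-1,3,5-trione (syncarpic acid) F1, a known compound, would be added to 2 under the iminium catalysis of step 1 with the same (R)-catalyst, a reaction type known for cyclic 1,3-diones and enals. This should give (4S)-2-hydroxy-6,6,8,8-tetramethyl-4-(2-methylpropyl)-3,4-dihydro-2H-chromene-5,7(6H,8H)-dione F2, and oxidation as in step 2 would return to the route at enol lactone 10.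

**Step 12.** The fully substituted pyrone anion may open only slowly, so that retro-Claisen loss of the side-chain acyl group takes over. Prolonged heating could also erode the stereocentre through reversible conjugate addition whenever one ring is not fully deprotonated. The fallback sets out from diketo ester 14 and avoids the pyrone altogether. Excess LiN(i-Pr)2 would form the polyanion of 14, which is acylated at the terminal acetyl methyl group by amide 17 (terminal acylation of a β-polycarbonyl polyanion). This gives triketo ester 19 as an isolated compound, which should undergo the Claisen closure with Mg(OMe)2 in methanol at room temperature and so return at 20.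

**Step 8.** Forming a carbanion at C4 next to the anionic ring B and the branched methine may be incomplete, and the hindered trianion may add to the amide sluggishly, leading to recovered 12 or to amide enolisation. The fallback sets out from 12 and removes one negative charge. Trimethylsilyldiazomethane should methylate only the strongly acidic ring B enol, giving methyl (5S)-5-(2-methoxy-3,3,5,5-tetramethyl-4,6-dioxocyclohex-1-en-1-yl)-2,7-dimethyl-3-oxooctanoate F3. Its ordinary dianion would be acetylated with 13 to methyl (5S)-4-acetyl-5-(2-methoxy-3,3,5,5-tetramethyl-4,6-dioxocyclohex-1-en-1-yl)-2,7-dimethyl-3-oxooctanoate F4. DBU would close 4-hydroxy-5-[(1S)-1-(2-methoxy-3,3,5,5-tetramethyl-4,6-dioxocyclohex-1-en-1-yl)-3-methylbutyl]-3,6-dimethyl-2H-pyran-2-one F5, and mild aqueous HCl in THF at room temperature would hydrolyse the vinylogous ester and return at 15.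

**Step 1.** The benzyloxy-substituted phenol may give insufficient facial selectivity, or competing alkylation para to the hydroxyl and double alkylation, since it is bulkier than the methoxy analogues for which the cascade is established. The fallback sets out from phenol 1 and creates the stereocentre by reduction instead of addition. A Pechmann condensation of 1 with ethyl 5-methyl-3-oxohexanoate F6 (Sc(OTf)3 catalysis) would give 5,7-bis(benzyloxy)-4-(2-methylpropyl)-2H-chromen-2-one F7. Asymmetric conjugate reduction with CuH (Cu(OAc)2, a DTBM-SEGPHOS enantiomer chosen to give the (S) product, (EtO)2MeSiH, t-BuOH) would then return at lactone 4.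

## Further compounds

F1 | step 4 | 2,2,4,4-tetramethylcyclohexane-1,3,5-trione (syncarpic acid) | CC1(C)C(=O)CC(=O)C(C)(C)C1=O
F2 | step 4 | (4S)-2-hydroxy-6,6,8,8-tetramethyl-4-(2-methylpropyl)-3,4-dihydro-2H-chromene-5,7(6H,8H)-dione | OC1C[C@H](CC(C)C)C2=C(O1)C(C)(C)C(=O)C(C)(C)C2=O
F0 | step 12 | none | none
F3 | step 8 | methyl (5S)-5-(2-methoxy-3,3,5,5-tetramethyl-4,6-dioxocyclohex-1-en-1-yl)-2,7-dimethyl-3-oxooctanoate | COC(=O)C(C)C(=O)C[C@H](CC(C)C)C1=C(OC)C(C)(C)C(=O)C(C)(C)C1=O
F4 | step 8 | methyl (5S)-4-acetyl-5-(2-methoxy-3,3,5,5-tetramethyl-4,6-dioxocyclohex-1-en-1-yl)-2,7-dimethyl-3-oxooctanoate | COC(=O)C(C)C(=O)C(C(C)=O)[C@H](CC(C)C)C1=C(OC)C(C)(C)C(=O)C(C)(C)C1=O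
F5 | step 8 | 4-hydroxy-5-[(1S)-1-(2-methoxy-3,3,5,5-tetramethyl-4,6-dioxocyclohex-1-en-1-yl)-3-methylbutyl]-3,6-dimethyl-2H-pyran-2-one | CC1=C([C@H](CC(C)C)C2=C(OC)C(C)(C)C(=O)C(C)(C)C2=O)C(O)=C(C)C(=O)O1
F6 | step 1 | ethyl 5-methyl-3-oxohexanoate | CCOC(=O)CC(=O)CC(C)C
F7 | step 1 | 5,7-bis(benzyloxy)-4-(2-methylpropyl)-2H-chromen-2-one | O=C1C=C(CC(C)C)c2c(OCc3ccccc3)cc(OCc3ccccc3)cc2O1
A1 | alternative 1 | methyl (3R)-3-[2-(benzyloxy)-6-hydroxy-3-methyl-4-(triisopropylsilyloxy)phenyl]-5-methylhexanoate | Oc1cc(O[Si](C(C)C)(C(C)C)C(C)C)c(C)c(OCc2ccccc2)c1[C@H](CC(C)C)CC(=O)OC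
A2 | alternative 1 | methyl (3R)-3-[2-(benzyloxy)-3-methyl-4-oxocyclobut-2-en-1-yl]-5-methylhexanoate | COC(=O)C[C@@H](CC(C)C)C1C(=O)C(C)=C1OCc1ccccc1
A3 | alternative 1 | (triisopropylsilyloxy)ethyne | C#CO[Si](C(C)C)(C(C)C)C(C)C
A4 | alternative 2 | 1-{2,6-bis(benzyloxy)-4-hydroxy-3-[(1S)-1-(2-hydroxy-3,3,5,5-tetramethyl-4,6-dioxocyclohex-1-en-1-yl)-3-methylbutyl]-5-methylphenyl}-3-phenylpropan-1-one | Cc1c(OCc2ccccc2)c(C(=O)CCc2ccccc2)c(OCc2ccccc2)c([C@H](CC(C)C)C2=C(O)C(C)(C)C(=O)C(C)(C)C2=O)c1O
A5 | alternative 2 | methyl 2,2,4-trimethyl-3-oxopentanoate | COC(=O)C(C)(C)C(=O)C(C)C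
A6 | alternative 2 | (4R)-5,7-bis(benzyloxy)-8-methyl-4-(2-methylpropyl)-6-(3-phenylpropanoyl)-3,4-dihydro-2H-chromen-2-one | O=C1C[C@@H](CC(C)C)c2c(OCc3ccccc3)c(C(=O)CCc3ccccc3)c(OCc3ccccc3)c(C)c2O1
A7 | alternative 3 | 3-hydroxy-4,4,6,6-tetramethyl-2-{(1S)-3-methyl-1-[2,4,6-tris(benzyloxy)-3-methylphenyl]butyl}cyclohex-2-ene-1,5-dione | Cc1c(OCc2ccccc2)cc(OCc2ccccc2)c([C@H](CC(C)C)C2=C(O)C(C)(C)C(=O)C(C)(C)C2=O)c1OCc1ccccc1
A8 | alternative 3 | 2,6-dimethyl-4-{(1R)-3-methyl-1-[2,4,6-tris(benzyloxy)-3-methylphenyl]butyl}heptane-3,5-dione | CC(C)C(=O)C(C(=O)C(C)C)[C@@H](CC(C)C)c1c(OCc2ccccc2)cc(OCc2ccccc2)c(C)c1OCc1ccccc1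
A9 | alternative 3 | dimethyl carbonate | COC(=O)OC
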